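The coupling partner in this flask could end in two ways, as target or as decomposed reagent.

    solid substrate ⇌ dissolved substrate, rate k1*(cs1 - [dissolved substrate]) while solid is left; crystals form when [dissolved substrate] > cs1 (cs1 = 36 mM, k1 = 0.0019 /s)
    dissolved substrate + coupling partner → target (k2 = 6.1 /M/s)
    solid product ⇌ target, rate k3*(cs3 - [target]) while solid is left; crystals form when [target] > cs3 (cs3 = 22 mM, k3 = 0.46 /s)
    coupling partner → decomposed reagent (k4 = 0.0050 /s)
    coupling partner + target ⇌ idle adduct, settled at all times (K5 = 14 /M)

solid substrate 0.050 M; coupling partner 0.0475 M; time 10 min

- target is meant together with its solid product and idle adduct
- solid, in amounts per volume of the solution: solid substrate, solid product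
- at the start none of the solid substrate is in solution
- run time (flask): 10 min

1. the target and solid product and idle adduct together standing at 10 min, as a percentage of the solid substrate charged
2. the change that raises the amount of target and solid product and idle adduct together at 10 min, in percent of the solid substrate charged most ("none" if none brings more than 2 percentage points) (south-west / north-east / north-west / west / none)
3. amount of target and solid product and idle adduct together at 10 min, in percent of the solid substrate charged, after south-west

- south-west: doubling the dissolution coefficient of step 1, all else as stated
- north-east: doubling the dissolution coefficient of step 3, all else as stated
- north-west: doubling the amount of coupling partner, all else as stated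
- west: doubling the solubility in step 3, all else as stated

Dissolved substrate had a half-life of 2.4 s against the partner as charged, far shorter than the 8.77 min time constant of dissolving. So I held it near zero and let the solid feed the solution at a steady 0.0821 /min, in fractions of the substrate charge, with dissolution as the rate-limiting step of target formation. In the same fractions, and leaving the idle adduct aside in this estimate, I let the partner fall by that feed plus its own decay, which opened at 0.285 /min. Integrating gave a logarithm, and I carried the result as the catch: the feed over the decay constant, times the natural logarithm of (feed plus opening decay) over feed 41.0 %.

That lay below the 44.0 % of the charge that saturates target, so I expected no solid product and no gain from north-east or west in this flask. South-west doubles the feed, for a catch of 55.1 %. North-west doubles the opening decay, for 56.7 %, so I chose north-west, narrowly.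

The forecast, stepping by hand from “Dissolution is slow compared with coupling”, gave 41.3 %, north-west and 54.8 %.

The flask stood at 39.6 %, 1.4 percentage points under the catch; north-west gained 17 points, south-west gained 14 points and reached 53.4 %. At 5.00 min the flask held dissolved substrate at 7.30 % of saturation and coupling partner at 4.98 % of its own charge. The neighbour flask with 0.19 M of coupling partner had a catch of 73.9 %, and it read 73.5 %.

Its constants were drawn at random within sensible limits; the rest is arithmetic.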